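Decide first what you will keep the books in: percent of the substrate, the limiting reagent, whose charge is smaller than the partner's.

| setting | theta | beta | north-west | south |
|---|---|---|---|---|
| substrate | 0.050 M | 0.050 M | 0.050 M | 0.050 M |
| partner | 0.062 M | 0.094 M | 0.125 M | 0.125 M |
| protic impurity | 0.025 M | 0.025 M | 0.0250 M | 0.0250 M |
| temperature | 58 °C | 74 °C | 60 °C | 70 °C |
| remark | run made earlier | run made earlier |  |  |
| time |  |  | 25 min | 25 min |

| run | time / min | substrate / % | target / % | homo product / % | isomer of the product / % | open intermediate / % |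
|---|---|---|---|---|---|---|
| theta | 4.00 | 79.3 | 0.1 | 0.3 | 0.3 | 20.7 |
| theta | 8.00 | 63.8 | 0.5 | 0.7 | 0 | 35.1 |
| theta | 12.0 | 50.5 | 2.3 | 1.8 | 0.6 | 45.8 |
| theta | 15.0 | 42.5 | 3.7 | 3.0 | 0.6 | 50.4 |
| theta | 20.0 | 32.1 | 6.3 | 5.5 | 1.5 | 55.4 |
| theta | 25.0 | 23.5 | 9.1 | 8.4 | 2.8 | 56.8 |
| theta | 30.0 | 18.3 | 11.7 | 10.8 | 5.1 | 55.1 |
| beta | 1.33 | 66.7 | 0.1 | 0 | 0.2 | 32.0 |
| beta | 2.00 | 55.3 | 1.3 | 0.7 | 0.5 | 43.7 |
| beta | 3.00 | 40.4 | 3.3 | 1.6 | 0.8 | 53.1 |
| beta | 4.00 | 30.0 | 6.0 | 3.3 | 1.3 | 59.4 |
| beta | 6.00 | 16.4 | 11.3 | 6.2 | 4.6 | 61.0 |
| beta | 10.0 | 5.0 | 18.8 | 12.1 | 14.2 | 50.1 |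
| beta | 15.0 | 1.0 | 22.9 | 15.9 | 25.4 | 34.4 |

(scatter of a reading: 0.3 percentage points)

- a species is counted by the substrate in it: one homo product counts as two

- which of these there is most of at the end, counted by the substrate in it, north-west (homo product / substrate / target / open intermediate / isomer of the product)
- which of these there is most of at the end, counted by the substrate in it, south (homo product / substrate / target / open intermediate / isomer of the product)
- final amount of the leader among these, as a percentage of the substrate charged, in north-west
- final amount of the leader among these, as a percentage of the substrate charged, in south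

The first entry is substrate still unconverted. In the theta run its logarithmic rate is 0.0580 min⁻¹ up to the first reading and about the same, 0.0566 min⁻¹, up to the last, when 18.3% remains. So in the theta run the substrate concentration sets a first-order rate, and this entry decays like a simple lag. The beta run gives 0.301 min⁻¹, and the two runs together an activation energy of 99.9 kJ mol⁻¹. That yields the substrate time constant, the time in which the substrate left falls by a factor of e: 14.2 min in north-west and 4.97 min in south.

The other entries hold what has left the first. At 25.0 min the theta run books 56.8% as open intermediate, 9.1% as target, 8.4% as homo product and 2.8% as isomer of the product. With its substrate these close at 100.6%. North-west runs 1.76 time constants, close to the theta run's last reading at 1.70, where open intermediate leads; the partner charges of the two differ, so booking open intermediate as the north-west leader is my judgement, not a reading. South runs 5.03, past the beta run's last reading at 4.52, where open intermediate (34.4%) is ahead of the isomer of the product (25.4%), so my reckoning leaves south undecided.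

The forecast gives open intermediate at 43% in north-west and isomer of the product at 36% in south. Its ground: “Substrate decay is clean first order and ignores partner depletion”.

North-west ends with open intermediate at 44.7% and south with isomer of the product at 37.2%.

    partner → second intermediate (k = 0.0580 min⁻¹, Ea = 111 kJ mol⁻¹)
    2 open intermediate → homo product (k = 0.194 L mol⁻¹ min⁻¹, Ea = 58.0 kJ mol⁻¹)
    target ⇌ isomer of the product (K = 1.90, k = 0.0544 min⁻¹, Ea = 102 kJ mol⁻¹, ΔH = −9.00 kJ mol⁻¹)
    partner + protic impurity → quenched reagent (k = 0.412 L mol⁻¹ min⁻¹, Ea = 50.0 kJ mol⁻¹)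
    substrate → open intermediate (k = 0.0713 min⁻¹, Ea = 99.0 kJ mol⁻¹)
    open intermediate + second intermediate → target (k = 0.534 L mol⁻¹ min⁻¹, Ea = 50.0 kJ mol⁻¹)
    (constants at 60 °C)

In north-west, 14.2 min puts the substrate at 17.2%, and the flask holds 16.8% with its partner down to 20% of charge. For the south flask read at 10 min, 4.97 min puts the substrate at 13.4%; that flask holds 13.3%, and its leader is open intermediate at 51.4%.

(Readings and results come from a simulation for substances that don't exist, noise included.)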